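The benzene ring C4a–C5–C6–C7–C8–C8a carries oxygen on C5, C7 and C8a, methyl on C6 and C8 and the C4 acyl carbon on C4a: the imprint of a folded poly-β-carbonyl chain. Everything rests on disconnecting C4a–C8a. A 4-hydroxy-3,5-dimethyl-2-pyrone bearing a 2,4-dioxoheptacosyl chain on its 6-position, whose lactone carbon is the future C8a, is opened by magnesium methoxide, and the C4a methylene then closes on the ester carbon in a Claisen condensation. This single operation makes the C4a–C8a bond, the hexasubstituted arene and the o-hydroxyaryl β-diketone, which acid dehydrates across O1–C2 to the chromone. The pyrone arises from three carbanion acylations with Weinreb amides.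

Key step: step 6

Remark: the target has no stereocentre and no stereogenic double bond, so no configuration has to be set; atom labels are those of the chromone (O1, C2, C3, C4, C4a, C5–C8, C8a).
Remark: methanolysis of the pyrone gives an ester that carries four ketone carbonyls (a 3,5,7,9-tetraoxo ester), and the ring-opened intermediate is named and drawn accordingly.
Remark: the pyrone 4-hydroxyl (the future C7–OH) stays free; as the pyronate it is a spectator in every carbanion step, so no protecting group is needed.

Step 1
Reactants: 1 ethyl 2-methyl-3-oxopentanoate; 2 N-methoxy-N-methylacetamide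
Product: 3 ethyl 2,4-dimethyl-3,5-dioxohexanoate (mixture of diastereomers and enol forms, used crude)
Conditions: LDA (2.1 equiv), THF, −78 → 0 °C; then 2 (1.05 equiv), −78 → 0 °C; aq. HCl
Reagents that add atoms: none
Why: Twofold deprotonation gives the β-keto ester dianion, whose γ-carbon (the ethyl CH2) is the more nucleophilic site and should be acetylated by the Weinreb amide through a chelated tetrahedral adduct that releases the ketone only on quench (γ-acylation of a β-keto ester dianion, Weinreb ketone synthesis); the two labile methine centres of 3 become sp2 carbons in step 2.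

Step 2
Reactants: 3 ethyl 2,4-dimethyl-3,5-dioxohexanoate
Product: 4 4-hydroxy-3,5,6-trimethyl-2H-pyran-2-one
Conditions: DBU (1.5 equiv), toluene, reflux; then 1 M HCl
Reagents that add atoms: none
Why: DBU enolises the diketone and the enolate oxygen of the terminal acetyl ketone should attack the ester carbonyl (6-exo-trig) with loss of ethanol, driven by formation of the stabilised 4-hydroxy-2-pyrone anion (base-mediated lactonisation of a 3,5-dioxo ester).

Step 3
Reactants: 4 4-hydroxy-3,5,6-trimethyl-2H-pyran-2-one; 2 N-methoxy-N-methylacetamide
Product: 5 4-hydroxy-3,5-dimethyl-6-(2-oxopropyl)-2H-pyran-2-one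
Conditions: LDA (2.2 equiv), THF, −78 °C; then 2 (1.1 equiv), −78 → 0 °C; 1 M HCl
Reagents that add atoms: none
Why: After the hydroxyl, the second equivalent of base removes a proton from the 6-methyl group, the only methyl vinylogous to the pyrone C4 carbonyl, and this lateral carbanion should be C-acetylated by the Weinreb amide via a stable chelate (lateral acylation of a 4-hydroxy-2-pyrone dianion, Weinreb ketone synthesis).

Step 4
Reactants: 6 tetracosanoic acid
Product: 8 N-methoxy-N-methyltetracosanamide, via N-tetracosanoylimidazole 7 (not isolated)
Conditions: CDI (1.2 equiv), THF, 50 °C; then MeNH(OMe)·HCl (1.5 equiv), 50 °C → rt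
Reagents that add atoms: N,O-dimethylhydroxylamine hydrochloride, CNOC.Cl; 1,1'-carbonyldiimidazole, O=C(n1ccnc1)n1ccnc1 (its imidazolyl group is held by 7 only and is displaced on the way to 8)
Why: CDI activates the acid as its acyl imidazole with loss of carbon dioxide, and the hydroxylamine, freed from its salt by the liberated imidazole, should displace imidazole (Weinreb amide formation through an acyl imidazole).

Step 5
Reactants: 5 4-hydroxy-3,5-dimethyl-6-(2-oxopropyl)-2H-pyran-2-one; 8 N-methoxy-N-methyltetracosanamide
Product: 9 4-hydroxy-3,5-dimethyl-6-(2,4-dioxoheptacosyl)-2H-pyran-2-one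
Conditions: 5 (1.1 equiv), LDA (3.4 equiv), THF, −78 → 0 °C; then 8 (1.0 equiv) in THF, 0 °C → rt; cold 1 M HCl
Reagents that add atoms: none
Why: Threefold deprotonation (hydroxyl, the methylene between pyrone and ketone, then the terminal methyl) leaves the last-formed methyl carbanion as the most nucleophilic site, and its addition to the Weinreb amide should give a chelated adduct that neither over-adds nor quenches unreacted trianion, so the 1,3-diketone appears only on work-up (terminal acylation of a β-dicarbonyl polyanion, Weinreb ketone synthesis).

Step 6
Reactants: 9 4-hydroxy-3,5-dimethyl-6-(2,4-dioxoheptacosyl)-2H-pyran-2-one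
Product: 11 1-(2,4,6-trihydroxy-3,5-dimethylphenyl)hexacosane-1,3-dione, via methyl 2,4-dimethyl-3,5,7,9-tetraoxodotriacontanoate 10 (not isolated)
Conditions: Mg(OMe)2 (8 equiv), MeOH–THF, reflux; then 1 M HCl, 0 °C
Reagents that add atoms: magnesium methoxide, C[O-].C[O-].[Mg+2] (its methoxy group is held by 10 only and leaves again as methanol; no reagent atom remains in 11)
Why: Methoxide delivered from magnesium adds to the Mg-coordinated lactone carbonyl C8a and opens the pyrone to the chelated methyl tetraketo ester 10, in which the C4a methylene sits between the C5 and C4 ketones. Its carbanion attacks the ester carbon C8a, methoxide is expelled and the cyclohexane-1,3,5-trione so formed tautomerises to the magnesium phenoxide of 11; the reaction type is the magnesium-alkoxide-induced recyclisation that turns tetraacetic lactone and related 6-acylmethyl-4-hydroxy-2-pyrones into acylphloroglucinols, a biomimetic polyketide Claisen cyclisation. The single ring closed is the benzene ring, formed 6-exo-trig at the ester carbonyl by a doubly stabilised enolate that may be drawn enolendo (towards C5) or enolexo (towards C4), both allowed for a six-membered ring. No stereocentre is formed, and the labile methine carbons C6 and C8 of 10 end as aromatic carbons. The step needs the Claisen closure C4a→C8a to beat the aldol closures C3→C7 and C8→C4: the C7 ketone lies between two methyl-bearing carbons and is held in a magnesium chelate, the C2/C4 diketone whose C3 would attack it is likewise chelated, and an aldol at C8 creates a quaternary carbon that cannot dehydrate to an arene and therefore reverts. Because both methyl groups already sit on C6 and C8 and only the Claisen product can aromatise, the equilibria should drain into 11.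

Step 7
Reactants: 11 1-(2,4,6-trihydroxy-3,5-dimethylphenyl)hexacosane-1,3-dione
Product: 12 5,7-dihydroxy-6,8-dimethyl-2-tricosyl-4H-chromen-4-one
Conditions: p-TsOH·H2O (0.2 equiv), toluene, reflux, Dean–Stark
Reagents that add atoms: none
Why: One of the two equivalent ortho hydroxyls should add to the protonated distal ketone (the future C2) and loss of water closes the O1–C2 bond of the γ-pyrone ring, leaving the other ortho hydroxyl as the hydrogen-bonded C5–OH (acid-catalysed cyclodehydration of an o-hydroxyaryl β-diketone, the closing stage of a Baker–Venkataraman chromone synthesis).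

Compound list
1 | ethyl 2-methyl-3-oxopentanoate (racemic, labile centre) | CCC(=O)C(C)C(=O)OCC | starting material
2 | N-methoxy-N-methylacetamide | CC(=O)N(C)OC | starting material
3 | ethyl 2,4-dimethyl-3,5-dioxohexanoate (diastereomer mixture, labile centres) | CC(=O)C(C)C(=O)C(C)C(=O)OCC | intermediate
4 | 4-hydroxy-3,5,6-trimethyl-2H-pyran-2-one | Cc1oc(=O)c(C)c(O)c1C | intermediate
5 | 4-hydroxy-3,5-dimethyl-6-(2-oxopropyl)-2H-pyran-2-one | CC(=O)Cc1oc(=O)c(C)c(O)c1C | intermediate
6 | tetracosanoic acid | CCCCCCCCCCCCCCCCCCCCCCCC(=O)O | starting material
7 | N-tetracosanoylimidazole, 1-(1H-imidazol-1-yl)tetracosan-1-one (not isolated) | CCCCCCCCCCCCCCCCCCCCCCCC(=O)n1ccnc1 | intermediate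
8 | N-methoxy-N-methyltetracosanamide | CCCCCCCCCCCCCCCCCCCCCCCC(=O)N(C)OC | intermediate
9 | 4-hydroxy-3,5-dimethyl-6-(2,4-dioxoheptacosyl)-2H-pyran-2-one | CCCCCCCCCCCCCCCCCCCCCCCC(=O)CC(=O)Cc1oc(=O)c(C)c(O)c1C | intermediate
10 | methyl 2,4-dimethyl-3,5,7,9-tetraoxodotriacontanoate (magnesium chelate in the flask, labile methine centres, not isolated) | CCCCCCCCCCCCCCCCCCCCCCCC(=O)CC(=O)CC(=O)C(C)C(=O)C(C)C(=O)OC | intermediate
11 | 1-(2,4,6-trihydroxy-3,5-dimethylphenyl)hexacosane-1,3-dione | CCCCCCCCCCCCCCCCCCCCCCCC(=O)CC(=O)c1c(O)c(C)c(O)c(C)c1O | intermediate
12 | 5,7-dihydroxy-6,8-dimethyl-2-tricosyl-4H-chromen-4-one | CCCCCCCCCCCCCCCCCCCCCCCc1cc(=O)c2c(O)c(C)c(O)c(C)c2o1 | target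

Total steps: 7. Longest linear sequence: 6 (steps 1, 2, 3, 5, 6, 7; step 4 is a one-step side branch).

Steps most likely to fail, riskiest first:

Step 6. The electron-rich, doubly methylated pyronate may resist methanolysis. The opened chain may also be lost to aldol closure or to retro-Claisen cleavage by methoxide before the Claisen closure occurs. The fallback buys the arene instead of building it; it sets out from 8 and comes back to the route at 11. Commercial 2',4',6'-trihydroxyacetophenone would be C-methylated at both free ring carbons (MeI, NaOMe, MeOH) to 1-(2,4,6-trihydroxy-3,5-dimethylphenyl)ethan-1-one F1. F1 would be converted with LiHMDS (5 equiv, THF, −78 → 0 °C) into its polylithium salt, whose ketone enolate should be C-acylated by Weinreb amide 8 in a crossed Claisen-type condensation to give 11, which then enters step 7.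

Step 5. Trianion formation may stay incomplete, or the trianion may deprotonate the α-methylene of the sparingly soluble C24 amide instead of adding to it, so that 5 is returned. The fallback replaces acylation by aldol addition and oxidation; it sets out from 8 and comes back at 9. Amide 8 would be reduced (LiAlH4, THF, 0 °C) to tetracosanal F2. The trianion of 5 (LDA, 3.3 equiv, THF, −78 °C) should add to F2 to give 4-hydroxy-6-(4-hydroxy-2-oxoheptacosyl)-3,5-dimethyl-2H-pyran-2-one F3 (racemic). IBX (EtOAc, reflux) should then oxidise the β-hydroxy ketone to the β-diketone 9.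

Step 3. Proton transfer between the dianion and the acetyl donor, or acylation on oxygen instead of on the lateral carbon, may limit conversion. The fallback again uses aldol addition and oxidation; it sets out from 4 and comes back at 5. The dianion of 4 (LDA, 2.2 equiv, THF, −78 °C) should add to acetaldehyde to give 4-hydroxy-6-(2-hydroxypropyl)-3,5-dimethyl-2H-pyran-2-one F4 (racemic), and IBX (DMSO, rt) should oxidise the secondary alcohol to ketone 5.

Further compounds
F1 | step 6 | 1-(2,4,6-trihydroxy-3,5-dimethylphenyl)ethan-1-one | CC(=O)c1c(O)c(C)c(O)c(C)c1O
F2 | step 5 | tetracosanal | CCCCCCCCCCCCCCCCCCCCCCCC=O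
F3 | step 5 | 4-hydroxy-6-(4-hydroxy-2-oxoheptacosyl)-3,5-dimethyl-2H-pyran-2-one (racemic) | CCCCCCCCCCCCCCCCCCCCCCCC(O)CC(=O)Cc1oc(=O)c(C)c(O)c1C
F4 | step 3 | 4-hydroxy-6-(2-hydroxypropyl)-3,5-dimethyl-2H-pyran-2-one (racemic) | CC(O)Cc1oc(=O)c(C)c(O)c1C
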